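I decided to keep books on E, taking one E for each Q or J made; its charge of 0.600 M matches D and X together, 0.600 M, so on that count the charge is stoichiometric.

| setting | dusk | winter | noon | cedar | birch |
|---|---|---|---|---|---|
| D | 0.20 M | 0.45 M | 0.30 M | 0.30 M | 0.30 M |
| X | 0.20 M | 0.45 M | 0.30 M | 0.30 M | 0.30 M |
| E | 0.60 M | 0.60 M | 0.60 M | 0.600 M | 0.600 M |
| L | 6 mM | 6 mM | 3 mM | 6.0 mM | 6.0 mM |
| temperature | −15 °C | 15 °C | −15 °C |  |  |
| remark | run made earlier | run made earlier | run made earlier | at −10 °C throughout | at −10 °C until 3.0 d, from then on at 40 °C |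
| time |  |  |  | 10 d | 10 d |

| run | time / d | Q / % | J / % | D / % |
|---|---|---|---|---|
| dusk | 0.833 | 2.7 | 0 | 46.2 |
| dusk | 2.50 | 14.1 | 1.4 | 36.1 |
| dusk | 5.00 | 27.4 | 3.3 | 23.0 |
| dusk | 8.00 | 38.5 | 6.9 | 12.8 |
| dusk | 10.0 | 42.8 | 7.2 | 7.2 |
| winter | 0.250 | 2.0 | 0 | 47.4 |
| winter | 0.500 | 3.5 | 0.6 | 46.5 |
| winter | 0.833 | 6.6 | 2.3 | 43.5 |
| winter | 1.67 | 14.1 | 3.8 | 36.8 |
| winter | 3.00 | 23.7 | 6.8 | 26.8 |
| noon | 0.833 | 1.4 | 0 | 48.9 |
| noon | 2.50 | 7.7 | 0.4 | 41.5 |
| noon | 5.00 | 16.6 | 2.4 | 32.7 |
| noon | 8.00 | 25.4 | 3.6 | 23.9 |
| noon | 10.0 | 30.2 | 4.0 | 19.9 |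

(standard deviation of a reading: 0.5 percentage points)

* the flask that ends with the higher excess of Q over J, or "neither" when 2 percentage points or less lies between them (cedar / birch / neither)
* excess of Q over J at the end, cedar
* excess of Q over J at the end, birch

- L is single-handed; D and X are mirror images of each other, charged as a racemate, each of them at the stated concentration
- as a solid, counted per litre of solution: E
- the analysis behind the earlier runs scatters by 0.5 percentage points, standard deviation
- at the start none of E is in solution
- an excess is the difference of the two amounts in percent of their sum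
- an excess is below zero if the other one leads

Entry one: 0.30 M of E goes to D, making Q. Entry two: the same amount stands open for X, making J. So a flask whose books close ends with Q and J equal and an excess near zero, and the question is how fast they close.

For that I read a feed rate, the moles of E per litre and day passing from the solid into product, with dissolved E taken as steady: 0.0853 M d⁻¹, a reading from the last interval of the winter run at 15 °C.

For birch's cold days I borrowed the dusk run, which had put 0.0620 M into product by 2.50 d. That leaves 0.538 M, which the feed rate delivers in 6.31 d, less than the 7.00 d birch spends at 40 °C, provided the warmer flask feeds no slower. So I expected birch's books to close, with an excess near zero. The noon run ended with 0.205 M of product; even doubled for its L, that is 0.410 M, less than the charge. So I expected cedar's books to stay open and cedar to end higher.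

The forecast also chose cedar, with 64% for cedar, but it put birch at 23%, well above my near zero, and its ground for the rate was: “Solid E remains, so the rate stays steady.”

The flasks gave cedar, with 61.6% for cedar and 1.43% for birch.

    G + L + D → L + Q (k = 24.0 M⁻² h⁻¹, Ea = 42.0 kJ mol⁻¹)
    G + L + X → L + J (k = 2.50 M⁻² h⁻¹, Ea = 62.0 kJ mol⁻¹)
    E ⇌ G, rate k3*(cs3 - [G]) while solid is left; crystals form when [G] > cs3 (solubility = 0.110 M, k = 0.0410 h⁻¹)
    (constants at −10 °C)

At the feed rate, the E that birch held at 3.00 d, 68.6% of its charge, needed 4.83 d, less than the 7.00 d left, and at 10.0 d birch held E 0%, Q 50.0% and J 48.6%. The neighbour of cedar with 0.015 M of L lost solid at an average 0.0511 M d⁻¹, slower than the feed rate, and ended with E 14.9%, Q 49.7%, J 20.4% and an excess of 41.9%.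

Readings and results stem from a simulated flask with constants of no real substance; the scatter is artificial.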